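**Plan**

1. Atom labels follow the target ring: O1, C2, C3, C4, C5, with C7 and C7' the benzylic carbons on C3 and C4 (compound names keep their own locants). The enabling feature is that C5 is a bare CH2 between O1 and the C4 stereocentre. One molecule of CO can therefore supply C5, bonding first to C4 of a C4=C7' styrene and then to O1, while C7' ends as the benzylic CH2.
2. Retrosynthetic cuts, in order: C5–H (back to the C5 lactol); O1–C5, C4–C5 and C7'–H together (directed hydroformylation with hemiacetal closure); the C2 oxidation level (CH2OH back to an acyl group); C3–C7 (enolate benzylation); acyl–N (auxiliary); aryl–C7' (Heck).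
3. Forward: the four-carbon chain is joined to the first arene, C3–C7 is made, the acyl group is reduced to free O1–H, and only then does the tetrahydrofuran ring, the sole ring formed, close in one step as a lactol, which is finally deoxygenated.
4. Stereochemistry: C3 (R) comes from an Evans alkylation on (R)-4-benzyloxazolidin-2-one. C4 (R) is set relative to C3 in the hydroformylation, by substrate control and then by equilibration to the trans lactol through the ring-opened hydroxy aldehyde.

Key step: step 5

**Step 1**
Reactants: 1 4-bromoveratrole (4-bromo-1,2-dimethoxybenzene); 2 but-3-enoic acid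
Product: 3 (E)-4-(3,4-dimethoxyphenyl)but-3-enoic acid
Conditions: Pd(OAc)2 (2 mol %), P(o-tol)3 (6 mol %), Et3N (2.5 equiv), MeCN, 90 °C; then aq. HCl, recrystallisation
Reagents that add atoms: none
Why: Mizoroki–Heck reaction: 1 adds oxidatively to zerovalent palladium (formed in situ from Pd(OAc)2 and the phosphine), the aryl group is transferred to the terminal alkene carbon of 2, and syn beta-hydride elimination toward the benzylic hydrogen gives the aryl-conjugated (E)-alkene with the CH2CO2H unit left intact.

**Step 2**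
Reactants: 3 (E)-4-(3,4-dimethoxyphenyl)but-3-enoic acid; 4 (R)-4-benzyloxazolidin-2-one
Product: 6 (R)-4-benzyl-3-[(E)-4-(3,4-dimethoxyphenyl)but-3-enoyl]oxazolidin-2-one, via mixed pivalic anhydride 5 (not isolated)
Conditions: t-BuCOCl, Et3N, THF, −20 °C; then LiCl, 4, −20 → 23 °C
Reagents that add atoms: none
Why: N-Acylation of the auxiliary through a mixed anhydride: t-BuCOCl converts 3 into 5, whose unhindered acyl carbon is attacked by the LiCl/Et3N-activated oxazolidinone, and the mild amine base leaves the beta,gamma-alkene in place.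

**Step 3**
Reactants: 6 (R)-4-benzyl-3-[(E)-4-(3,4-dimethoxyphenyl)but-3-enoyl]oxazolidin-2-one; 7 3,4-dimethoxybenzyl bromide
Product: 9 (R)-4-benzyl-3-[(2R,3E)-2-(3,4-dimethoxybenzyl)-4-(3,4-dimethoxyphenyl)but-3-enoyl]oxazolidin-2-one, via sodium dienolate 8 (not isolated)
Conditions: NaN(SiMe3)2 (1.1 equiv), THF, −78 °C; then 7 (1.5 equiv), −78 → −40 °C; aq. NH4Cl
Reagents that add atoms: none
Why: Evans asymmetric alkylation: the chelated (Z)-sodium dienolate 8 reacts with the benzylic bromide at its alpha carbon, the kinetically preferred site of a dienolate, on the face away from the benzyl group of the auxiliary, which sets the (R) centre that becomes C3 of the target.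

**Step 4**
Reactants: 9 (R)-4-benzyl-3-[(2R,3E)-2-(3,4-dimethoxybenzyl)-4-(3,4-dimethoxyphenyl)but-3-enoyl]oxazolidin-2-one
Product: 10 (2R,3E)-2-(3,4-dimethoxybenzyl)-4-(3,4-dimethoxyphenyl)but-3-en-1-ol
Conditions: LiBH4 (2 equiv), H2O (1 equiv), Et2O, 0 °C
Reagents that add atoms: none
Why: Reductive cleavage of the N-acyloxazolidinone: LiBH4 attacks the exocyclic imide carbonyl and takes it down to the primary alcohol without touching the styrene or the neighbouring stereocentre, which is no longer enolisable once the carbonyl is gone.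

**Step 5**
Reactants: 10 (2R,3E)-2-(3,4-dimethoxybenzyl)-4-(3,4-dimethoxyphenyl)but-3-en-1-ol; 11 carbon monoxide
Product: 15 (3R,4R)-3,4-bis(3,4-dimethoxybenzyl)tetrahydrofuran-2-ol (mixture of anomers), via substrate phosphinite 12 (not isolated), via formyl phosphinite 13 (not isolated), via open hydroxy aldehyde 14 (not isolated)
Conditions: Rh(acac)(CO)2 (2 mol %), Ph2POMe (10 mol %), 4 Å MS, CO/H2 (1:1, 30 bar), THF, 50 °C; then DBU (0.2 equiv), THF, 23 °C
Reagents that add atoms: none
Why: Ph2POMe trades its methoxy group for the primary hydroxyl of 10, and in phosphinite 12 the phosphorus carries the monovalent rhodium hydride to the alkene, so that rhodium bonds to C4 within a six-membered Rh–P–O1–C2–C3–C4 chelate and hydrogen goes to C7'; CO insertion and hydrogenolysis then give formyl phosphinite 13 (C4–C5 bond), and transfer of the Ph2P group to fresh 10 or to methanol releases hydroxy aldehyde 14. The closest known reaction type is the branched-selective hydroformylation of homoallylic alcohols with a catalytic, reversibly bound phosphinite directing group, which delivers gamma-lactols. The tetrahydrofuran ring closes when O1 adds to the C5 carbonyl of 14, a 5-exo-trig hemiacetalisation. The new C4 centre is governed by the existing C3 centre: with the C3 benzyl group pseudo-equatorial in the chelate, syn addition of Rh–H to the (E)-alkene is expected to set the formyl group anti to it, and since C4 remains epimerisable through 14, the DBU treatment funnels any cis material into the more stable trans-(3R,4R) lactol. The selectivity required is regiochemical, C4 against the benzylic C7' that an undirected styrene hydroformylation favours, and the homoallylic spacing O1–C2–C3–C4=C7' secures it because only rhodium at C4 fits the chelate.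

**Step 6**
Reactants: 15 (3R,4R)-3,4-bis(3,4-dimethoxybenzyl)tetrahydrofuran-2-ol (mixture of anomers)
Product: 17 (3R,4R)-3,4-bis(3,4-dimethoxybenzyl)tetrahydrofuran (target), via oxocarbenium ion 16 (not isolated)
Conditions: Et3SiH (3 equiv), BF3·OEt2 (1.5 equiv), CH2Cl2, −78 → −20 °C
Reagents that add atoms: none
Why: Ionic hydrogenation of a lactol: BF3 ionises the hemiacetal hydroxyl to oxocarbenium ion 16, and at low temperature Et3SiH transfers hydride to C5 faster than the ion can lose a proton or be attacked by an arene, so C3 and C4 are carried through unchanged.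

**Compound list**

1 | 4-bromoveratrole (4-bromo-1,2-dimethoxybenzene) | COc1ccc(Br)cc1OC | starting material
2 | but-3-enoic acid | C=CCC(=O)O | starting material
3 | (E)-4-(3,4-dimethoxyphenyl)but-3-enoic acid | COc1ccc(/C=C/CC(=O)O)cc1OC | intermediate
4 | (R)-4-benzyloxazolidin-2-one | O=C1N[C@H](Cc2ccccc2)CO1 | starting material
5 | (E)-4-(3,4-dimethoxyphenyl)but-3-enoic pivalic anhydride | COc1ccc(/C=C/CC(=O)OC(=O)C(C)(C)C)cc1OC | intermediate
6 | (R)-4-benzyl-3-[(E)-4-(3,4-dimethoxyphenyl)but-3-enoyl]oxazolidin-2-one | COc1ccc(/C=C/CC(=O)N2[C@H](Cc3ccccc3)COC2=O)cc1OC | intermediate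
7 | 3,4-dimethoxybenzyl bromide | COc1ccc(CBr)cc1OC | starting material
8 | sodium (1Z,3E)-1-[(R)-4-benzyl-2-oxooxazolidin-3-yl]-4-(3,4-dimethoxyphenyl)buta-1,3-dien-1-olate | [Na+].[O-]/C(=C\C=C\c1ccc(OC)c(OC)c1)N1[C@H](Cc2ccccc2)COC1=O | intermediate
9 | (R)-4-benzyl-3-[(2R,3E)-2-(3,4-dimethoxybenzyl)-4-(3,4-dimethoxyphenyl)but-3-enoyl]oxazolidin-2-one | COc1ccc(C[C@H](/C=C/c2ccc(OC)c(OC)c2)C(=O)N2[C@H](Cc3ccccc3)COC2=O)cc1OC | intermediate
10 | (2R,3E)-2-(3,4-dimethoxybenzyl)-4-(3,4-dimethoxyphenyl)but-3-en-1-ol | COc1ccc(C[C@H](/C=C/c2ccc(OC)c(OC)c2)CO)cc1OC | intermediate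
11 | carbon monoxide | [C-]#[O+] | starting material
12 | (2R,3E)-2-(3,4-dimethoxybenzyl)-4-(3,4-dimethoxyphenyl)but-3-en-1-yl diphenylphosphinite | COc1ccc(C[C@H](/C=C/c2ccc(OC)c(OC)c2)COP(c2ccccc2)c2ccccc2)cc1OC | intermediate
13 | (2R,3R)-2,3-bis(3,4-dimethoxybenzyl)-4-oxobutyl diphenylphosphinite | COc1ccc(C[C@@H](COP(c2ccccc2)c2ccccc2)[C@H](C=O)Cc2ccc(OC)c(OC)c2)cc1OC | intermediate
14 | (2R,3R)-2,3-bis(3,4-dimethoxybenzyl)-4-hydroxybutanal | COc1ccc(C[C@@H](CO)[C@H](C=O)Cc2ccc(OC)c(OC)c2)cc1OC | intermediate
15 | (3R,4R)-3,4-bis(3,4-dimethoxybenzyl)tetrahydrofuran-2-ol (mixture of anomers) | COc1ccc(C[C@H]2COC(O)[C@@H]2Cc2ccc(OC)c(OC)c2)cc1OC | intermediate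
16 | (3R,4R)-3,4-bis(3,4-dimethoxybenzyl)-3,4-dihydro-2H-furan-1-ium hydroxytrifluoroborate (oxocarbenium ion) | COc1ccc(C[C@H]2C[O+]=C[C@@H]2Cc2ccc(OC)c(OC)c2)cc1OC.O[B-](F)(F)F | intermediate
17 | (3R,4R)-3,4-bis(3,4-dimethoxybenzyl)tetrahydrofuran | COc1ccc(C[C@H]2COC[C@@H]2Cc2ccc(OC)c(OC)c2)cc1OC | target

**Totals**

Total step count: 6.
Longest linear sequence: 6 steps (1 → 3 → 6 → 9 → 10 → 15 → 17).

**Steps most likely to fail**

1. Step 5. Whenever the substrate is not phosphinite-bound, the rhodium hydride can add the undirected way and put the metal on the benzylic C7'. The 1,2-disubstituted styrene may also turn over slowly, and reversible beta-hydride elimination could move the alkene toward C3. The fallback uses known chemistry and replaces the carbonylation by a radical ring closure that forms the same C4–C5 bond. It sets out from 10. Williamson etherification with chloromethyl phenyl selenide (NaH, NaI cat., THF) should give {[(2R,3E)-2-(3,4-dimethoxybenzyl)-4-(3,4-dimethoxyphenyl)but-3-en-1-yl]oxy}methyl phenyl selenide F1. Bu3SnH and AIBN (benzene, 80 °C, slow addition) should then generate the O1–CH2 radical, which closes 5-exo-trig onto C4 of the styrene, and the benzylic C7' radical is reduced by the stannane. A chair-like transition state with the C3 benzyl group pseudo-equatorial favours the trans ring. The sequence comes back to the route at target 17, bypassing 15 and step 6.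

2. Step 3. The aryl-extended dienolate may alkylate partly at its gamma carbon. Proton exchange between product and enolate could also erode the alpha configuration or pull the alkene into conjugation with the imide. The fallback sets out from 4 and 7 and introduces the aryl group only after the stereocentre has lost its acidic hydrogen. Acylation of 4 with (E)-crotonic anhydride (Et3N, LiCl, THF) gives (R)-4-benzyl-3-[(E)-but-2-enoyl]oxazolidin-2-one F2. NaN(SiMe3)2 at −78 °C removes a gamma hydrogen to give sodium (Z)-1-[(R)-4-benzyl-2-oxooxazolidin-3-yl]buta-1,3-dien-1-olate F3, which 7 alkylates at the alpha carbon with the same facial bias to give (R)-4-benzyl-3-[(R)-2-(3,4-dimethoxybenzyl)but-3-enoyl]oxazolidin-2-one F4. LiBH4 (H2O, Et2O, 0 °C) gives (R)-2-(3,4-dimethoxybenzyl)but-3-en-1-ol F5. Cross-metathesis of F5 with 3,4-dimethoxystyrene under (H2IMes)(PCy3)Cl2Ru=CHPh (second-generation Grubbs catalyst, CH2Cl2, 40 °C) should install the (E)-styrene and return to the route at 10.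

3. Step 6. The oxocarbenium ion may be captured by an electron-rich veratryl ring in an intramolecular Friedel–Crafts reaction, or it may lose the C4 proton to an enol ether and so lose the trans relation. The fallback sets out from 15 and avoids any cation. NaBH4 (MeOH, 0 °C) reduces the open form to (2R,3R)-2,3-bis(3,4-dimethoxybenzyl)butane-1,4-diol F6. TsCl (1.05 equiv) in pyridine gives (2R,3R)-2,3-bis(3,4-dimethoxybenzyl)-4-hydroxybutyl 4-methylbenzenesulfonate F7, which is not isolated because the remaining hydroxyl displaces the tosylate (5-exo-tet). Neither stereocentre is touched, and the sequence returns to the route at 17.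

**Further compounds**

F1 | step 5 | {[(2R,3E)-2-(3,4-dimethoxybenzyl)-4-(3,4-dimethoxyphenyl)but-3-en-1-yl]oxy}methyl phenyl selenide | COc1ccc(C[C@H](/C=C/c2ccc(OC)c(OC)c2)COC[Se]c2ccccc2)cc1OC
F2 | step 3 | (R)-4-benzyl-3-[(E)-but-2-enoyl]oxazolidin-2-one | C/C=C/C(=O)N1[C@H](Cc2ccccc2)COC1=O
F3 | step 3 | sodium (Z)-1-[(R)-4-benzyl-2-oxooxazolidin-3-yl]buta-1,3-dien-1-olate | [Na+].[O-]/C(=C\C=C)N1[C@H](Cc2ccccc2)COC1=O
F4 | step 3 | (R)-4-benzyl-3-[(R)-2-(3,4-dimethoxybenzyl)but-3-enoyl]oxazolidin-2-one | COc1ccc(C[C@H](C=C)C(=O)N2[C@H](Cc3ccccc3)COC2=O)cc1OC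
F5 | step 3 | (R)-2-(3,4-dimethoxybenzyl)but-3-en-1-ol | COc1ccc(C[C@H](C=C)CO)cc1OC
F6 | step 6 | (2R,3R)-2,3-bis(3,4-dimethoxybenzyl)butane-1,4-diol | COc1ccc(C[C@@H](CO)[C@H](CO)Cc2ccc(OC)c(OC)c2)cc1OC
F7 | step 6 | (2R,3R)-2,3-bis(3,4-dimethoxybenzyl)-4-hydroxybutyl 4-methylbenzenesulfonate | COc1ccc(C[C@@H](COS(=O)(=O)c2ccc(C)cc2)[C@H](CO)Cc2ccc(OC)c(OC)c2)cc1OC
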